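**The vessels.** A closed flask, a tank and a dosed flask take the same charge, so I compare them by the age of the converted X.

| flask | X | G | remark | time |
|---|---|---|---|---|
| north-west | 0.050 M | 2.5 mM | run made earlier |  |
| east | 0.025 M | 2.5 mM | run made earlier |  |
| south-east | 0.038 M | 2.5 mM | run made earlier |  |
| violet | 0.050 M | 2.50 mM | a closed flask charged with all of it at once and left for 30 min | 30 min |
| ochre | 0.050 M | 2.50 mM | a single well-mixed tank run continuously and read at steady state, 30 min in it on average |  |
| blue | 0.050 M (fed, over 24.0 min) | 2.50 mM | a stirred flask in which X is dosed at a steady rate over 24.0 min without added volume, worked up at 30 min | 30 min |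

| run | time / min | Z / % | Q / % |
|---|---|---|---|
| north-west | 5.00 | 20.7 | 8.7 |
| north-west | 10.0 | 34.7 | 15.7 |
| north-west | 15.0 | 44.5 | 21.1 |
| north-west | 20.0 | 50.2 | 24.7 |
| north-west | 25.0 | 54.0 | 26.6 |
| north-west | 30.0 | 56.3 | 28.2 |
| east | 3.00 | 14.0 | 5.2 |
| east | 5.00 | 21.3 | 8.9 |
| east | 8.00 | 29.7 | 13.0 |
| east | 12.0 | 39.2 | 18.2 |
| east | 20.0 | 50.6 | 24.6 |
| east | 40.0 | 59.2 | 30.7 |
| south-east | 3.00 | 13.5 | 5.1 |
| south-east | 5.00 | 21.0 | 9.0 |
| south-east | 8.00 | 30.1 | 13.1 |
| south-east | 12.0 | 38.8 | 17.8 |
| south-east | 20.0 | 50.6 | 24.4 |
| south-east | 40.0 | 59.5 | 30.9 |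

(each reading ± 0.3 percentage points)

1. the set-up with the highest share of Z in all that became Z or Q or J, at the outlet or at the end ("none" if the first two lie within 2 percentage points) (violet / ochre / blue / none)
2. share of Z in all that became Z or Q or J, at the outlet or at the end, violet
3. share of Z in all that became Z or Q or J, at the outlet or at the end, ochre
4. share of Z in all that became Z or Q or J, at the outlet or at the end, blue

- the stated concentrations are those of everything mixed, before any reaction; amounts are the same in each set-up
- the feed brings no volume worth counting
- the earlier runs were made in a closed, stirred flask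

**Reading age.** At 20.0 min, Z reads 50.2%, 50.6% and 50.6% for cX of 0.050 M, 0.025 M and 0.038 M, so I let each portion of X age along one percent curve. Blue's portions end 6.00 min to 30 min old; violet's are all 30 min old. Ochre holds ages past the readings, so it stays outside my bracket.

**The bracket.** I read the selectivity as Z/(Z+Q), leaving out the unread J. The north-west run gives 70.4% at 5.00 min and 66.6% at 30.0 min. Taking the share to fall with age, I hold blue's lead to 3.8 percentage points from above, as the first reading is younger than blue's youngest portion. From below, blue holds nothing older than violet, so I take no lead as the floor. Averaging Z and Q over the readings tightens this: blue gets 67.6%, a difference of 0.93 points. This is the age lead, blue's share less violet's on one batch curve. Ochre's ages average 30 min, as violet's do, so I assume it leads neither by the margin. The lead stands below the margin of 2 points, so I commit to none.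

**The forecast.** It says blue, with violet 64.1%, ochre 62% and blue 66.1%, adding “the call is marginal”. Its lead of 2 points lies inside my bracket, above my tightened value.

**The flask.** Violet gives 65.3%, ochre 64.9% and blue 66.3%, so the call is none; with J counted, blue's age lead over violet is 1.0 point.

    X ⇌ D (K = 11.0, k = 0.0260 /min)
    X ⇌ Z (K = 14.0, k = 0.0510 /min)
    D → Q (k = 1.40 /min)
    D ⇌ E (K = 1.10, k = 0.120 /min)
    E → J (k = 0.390 /min)
    D + G → L (k = 12.0 /M/min)

**The rates.** In blue at 30.0 min, by forward rates, X goes to Z 2.0 times as fast as to D, and D goes to Q 12 times as fast as to E. Held until 300 min, blue's share is 47.8% and violet's 47.1%, an age lead of 0.70 points.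

The readings were generated by integration for an exercise, noise included.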